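**Plan**

1. Retrosynthesis (germacranolide numbering: ring C1–C10 with CO2Me on C10, CH2OH on C4, lactone O on C6, C7 the ring-fusion CH, angelate on C8; C11, C12, C13 = lactone α-carbon, C=O, =CH2): cut C12–O6 and C11–C12 (CO insertion), then the angelate C8–O bond (with inversion), then C1=C10 (metathesis), and last O6–C6 together with C11–C7.
2. Enabling feature: the lactone atoms O6–C6–C7–C11 are a masked Δ2-isoxazoline, and C8, the neighbour of C7, bears an oxygen. A one-carbon ether from O8 (the future C13) therefore holds a nitrile oxide carbon (C11) over C7, so the dipole adds across the E C6=C7 alkene inside a temporary tetrahydrofuran ring O8–C13–C11–C7–C8.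
3. Forward order: auxiliary alkylation (C4) → alkenylzinc addition (E C6=C7, C8–OH) → O8 tether → intramolecular nitrile oxide cycloaddition (isoxazoline and tetrahydrofuran rings) → acrylate → ten-membered ring by metathesis → N–O cleavage → SmI2 opening of the tetrahydrofuran at C13–O8 → angelate → α-methylene lactone ring last.
4. Stereochemistry: C4 from the oxazolidinone; C8 from the chiral ligand, made on purpose as 8S; C6 and C7 from the cycloaddition (E alkene gives the trans pair, the tether puts C11 anti to O8); C8 is inverted to 8R when angelic acid is introduced; the C1=C10 geometry is imposed by the ten-membered ring.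

Key step: step 9

Remark: the tethered cycloaddition is taken to place the C9 chain on the exo face of the new bicycle (C11 anti to O8), as is usual for a five-membered tether with an allylic substituent; the route therefore carries 8S until step 15.

**Route**

Step 1
Reactants: 1 (S)-4-benzyloxazolidin-2-one; 2 hex-5-enoyl chloride
Product: 3 (S)-4-benzyl-3-(hex-5-enoyl)oxazolidin-2-one
Conditions: Et3N, DMAP (cat.), CH2Cl2, 0 °C to rt
Reagents that add atoms: none
Why: DMAP-catalysed N-acylation of an oxazolidinone by an acid chloride is routine, forms no stereocentre and leaves the terminal alkene untouched.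

Step 2
Reactants: 3 (S)-4-benzyl-3-(hex-5-enoyl)oxazolidin-2-one; 4 propargyl bromide
Product: 6 (S)-4-benzyl-3-[(2R)-2-(prop-2-yn-1-yl)hex-5-enoyl]oxazolidin-2-one, via sodium enolate 5 (not isolated)
Conditions: NaN(SiMe3)2, THF, −78 °C; then 4, −78 to −40 °C
Reagents that add atoms: none
Why: Evans asymmetric alkylation, in which the chelated sodium (Z)-enolate 5 is attacked by the reactive propargylic bromide on the face away from the benzyl group, should set C4 as R.

Step 3
Reactants: 6 (S)-4-benzyl-3-[(2R)-2-(prop-2-yn-1-yl)hex-5-enoyl]oxazolidin-2-one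
Product: 7 (2R)-2-(but-3-en-1-yl)pent-4-yn-1-ol
Conditions: LiBH4, MeOH (1 equiv), Et2O, 0 °C
Reagents that add atoms: none
Why: Reductive cleavage of the N-acyloxazolidinone with LiBH4 should give the primary alcohol (C15) without epimerising C4 or reducing alkyne and alkene, and returns the auxiliary.

Step 4
Reactants: 7 (2R)-2-(but-3-en-1-yl)pent-4-yn-1-ol
Product: 8 tert-butyl{[(2R)-2-(but-3-en-1-yl)pent-4-yn-1-yl]oxy}dimethylsilane
Conditions: TBSCl, imidazole, DMF, rt
Reagents that add atoms: tert-butyldimethylsilyl chloride, CC(C)(C)[Si](C)(C)Cl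
Why: Routine silyl ether formation protects the C15 hydroxyl against the organometallic, basic and acylating steps that follow.

Step 5
Reactants: 9 3-bromobut-3-en-1-ol
Product: 10 3-bromobut-3-enal
Conditions: Dess–Martin periodinane, CH2Cl2, 0 °C; used at once as a cold solution
Reagents that add atoms: none
Why: Dess–Martin oxidation under non-basic conditions should give the β,γ-unsaturated aldehyde without moving the 2-bromoalkene into conjugation.

Step 6
Reactants: 8 tert-butyl{[(2R)-2-(but-3-en-1-yl)pent-4-yn-1-yl]oxy}dimethylsilane; 10 3-bromobut-3-enal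
Product: 13 (4S,5E,8R)-2-bromo-8-{[tert-butyl(dimethyl)silyl]oxymethyl}dodeca-1,5,11-trien-4-ol, via alkenylzirconocene chloride 11 (not isolated), via alkenyl(methyl)zinc 12 (not isolated)
Conditions: Cp2Zr(H)Cl, CH2Cl2, rt; Me2Zn, toluene, −65 °C; (+)-MIB [(2R)-3-exo-morpholinoisoborneol, 10 mol %], then 10, −30 to 0 °C; aq. NH4Cl
Reagents that add atoms: none
Why: Hydrozirconation adds Zr–H syn and only to the terminal alkyne (giving the E alkene C6=C7), and after transmetalation the ligand-accelerated catalytic asymmetric alkenylzinc addition forms C7–C8, the amino alcohol ligand being the enantiomer that directs attack to the Re face of the aldehyde so that C8 should be S.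

Step 7
Reactants: 13 (4S,5E,8R)-2-bromo-8-{[tert-butyl(dimethyl)silyl]oxymethyl}dodeca-1,5,11-trien-4-ol; 14 tert-butyl bromoacetate
Product: 16 tert-butyl 2-{[(4S,5E,8R)-2-bromo-8-{[tert-butyl(dimethyl)silyl]oxymethyl}dodeca-1,5,11-trien-4-yl]oxy}acetate, via sodium alkoxide 15 (not isolated)
Conditions: NaH, THF, 0 °C; then 14, n-Bu4NI (cat.), 0 °C to rt
Reagents that add atoms: none
Why: Williamson etherification of the secondary alkoxide with the activated α-bromo ester installs the two-carbon tether (future C13 and C11) on O8 without touching the vinyl bromide.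

Step 8
Reactants: 16 tert-butyl 2-{[(4S,5E,8R)-2-bromo-8-{[tert-butyl(dimethyl)silyl]oxymethyl}dodeca-1,5,11-trien-4-yl]oxy}acetate
Product: 18 2-{[(4S,5E,8R)-2-bromo-8-{[tert-butyl(dimethyl)silyl]oxymethyl}dodeca-1,5,11-trien-4-yl]oxy}acetaldehyde oxime, via aldehyde 17 (not isolated)
Conditions: i-Bu2AlH, CH2Cl2, −78 °C; MeOH; then NH2OH·HCl, pyridine, MeOH, 0 °C to rt
Reagents that add atoms: hydroxylamine hydrochloride, [NH3+]O.[Cl-]
Why: Partial reduction of the tert-butyl α-alkoxy ester (tetrahedral aluminate stable at −78 °C) gives aldehyde 17, which is condensed in the same flask with hydroxylamine to the aldoxime.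

Step 9
Reactants: 18 2-{[(4S,5E,8R)-2-bromo-8-{[tert-butyl(dimethyl)silyl]oxymethyl}dodeca-1,5,11-trien-4-yl]oxy}acetaldehyde oxime
Product: 20 bicyclic furo[3,4-c]isoxazoline (4R,6R,7R,8S), via nitrile oxide 19 (not isolated)
Conditions: PhI(OAc)2, CF3CO2H (cat.), MeOH, 0 °C to rt, 0.01 M, slow addition of the oxidant
Reagents that add atoms: none
Why: Oxidation of the aldoxime gives nitrile oxide 19, whose carbon (C11) is held by the O8–C13 ether next to C7, so the concerted suprafacial (3+2) cycloaddition can only deliver C11 to C7 and the dipole oxygen to C6; the closest known reaction type is the intramolecular nitrile oxide–alkene cycloaddition of α-allyloxy aldoximes to furo[3,4-c]isoxazolines. The tetrahydrofuran ring (O8–C13–C11–C7–C8) closes in the fused 5-exo sense and the Δ2-isoxazoline (O6–N=C11–C7–C6) is the cycloadduct ring itself. C6 and C7 are set relative to each other by the E geometry of the C6=C7 alkene, since syn addition gives the trans-4,5-disubstituted isoxazoline and hence the trans ring fusion of the later lactone. C7 is set relative to C8 by the allylic stereocentre in the tether: in the transition state H8 eclipses the alkene (least 1,3-allylic strain) and the C9 chain points away from the dipole, so C9 should end cis to H7 and C11 anti to O8, which is why C8 was made S and is inverted later. Site selectivity over the terminal alkene and the 2-bromoalkene follows from the five-membered tether ring (the other alkenes would need rings of seven or more atoms or the electronically mismatched orientation), and high dilution suppresses dimerisation of the nitrile oxide.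

Step 10
Reactants: 20 bicyclic furo[3,4-c]isoxazoline (4R,6R,7R,8S)
Product: 21 bicyclic isoxazoline methyl acrylate (4R,6R,7R,8S)
Conditions: Pd(OAc)2 (5 mol %), PPh3, CO (1 atm), MeOH, Et3N, DMF, 60 °C
Reagents that add atoms: carbon monoxide, [C-]#[O+]; methanol, CO
Why: Palladium-catalysed alkoxycarbonylation (oxidative addition to the vinyl bromide, CO insertion, methanolysis) converts the 2-bromoallyl group into the 2-substituted methyl acrylate (C10 and C14) now that the dipole has been consumed.

Step 11
Reactants: 21 bicyclic isoxazoline methyl acrylate (4R,6R,7R,8S)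
Product: 22 tricyclic isoxazoline with the ten-membered ring closed (4R,6R,7R,8S; 1(10)E)
Conditions: second-generation Hoveyda–Grubbs catalyst (10 mol %), toluene, 1 mM, 80 °C
Reagents that add atoms: none
Why: Ring-closing metathesis between the terminal alkene (C1) and the acrylate (C10) is helped by both chains lying on the convex face of the bicycle, and the ten-membered ring should accept only the cis ring olefin, which is the required E enoate.

Step 12
Reactants: 22 tricyclic isoxazoline with the ten-membered ring closed (4R,6R,7R,8S; 1(10)E)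
Product: 23 β-hydroxy ketone with fused tetrahydrofuran-3-one (4R,6R,7S,8S)
Conditions: Mo(CO)6, MeCN–H2O (15:1), 80 °C
Reagents that add atoms: water, O
Why: Mo(CO)6-mediated reductive N–O cleavage of the Δ2-isoxazoline and hydrolysis of the resulting imine unmask the aldol-type β-hydroxy ketone (C6–OH, C11=O) under neutral conditions that should neither epimerise C7 nor reduce the enoate.

Step 13
Reactants: 23 β-hydroxy ketone with fused tetrahydrofuran-3-one (4R,6R,7S,8S)
Product: 24 C6 triethylsilyl ether of 23 (4R,6R,7R,8S)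
Conditions: Et3SiOTf, 2,6-lutidine, CH2Cl2, −78 °C
Reagents that add atoms: triethylsilyl trifluoromethanesulfonate, CC[Si](CC)(CC)OS(=O)(=O)C(F)(F)F
Why: Silylation of the only free hydroxyl (C6) keeps it out of the later Mitsunobu reaction and reserves it for the final lactonisation.

Step 14
Reactants: 24 C6 triethylsilyl ether of 23 (4R,6R,7R,8S)
Product: 26 C11 enol triflate with free C8 hydroxyl (4R,6R,7R,8S), via samarium enolate 25 (not isolated)
Conditions: SmI2 (2.2 equiv), THF–DMPU, −78 °C; then N-(5-chloro-2-pyridyl)bis(trifluoromethanesulfonimide), −78 to 0 °C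
Reagents that add atoms: N-(5-chloro-2-pyridyl)bis(trifluoromethanesulfonimide), O=S(=O)(N(c1ccc(Cl)cn1)S(=O)(=O)C(F)(F)F)C(F)(F)F
Why: SmI2 reduction of the α-alkoxy ketone (ketyl formation, then scission of the C13–O8 bond) opens the temporary tetrahydrofuran, frees O8 and gives the trivalent samarium enolate 25 regiospecifically at C11=C13, which is O-sulfonylated by the pyridyl triflimide to the 2-triflyloxy-1-alkene.

Step 15
Reactants: 26 C11 enol triflate with free C8 hydroxyl (4R,6R,7R,8S); 27 angelic acid
Product: 28 C8 angelate enol triflate (4R,6R,7R,8R)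
Conditions: PPh3, diisopropyl azodicarboxylate, toluene, 0 °C to rt
Reagents that add atoms: none
Why: Mitsunobu esterification with angelic acid proceeds by SN2 displacement of the oxyphosphonium group, which should invert C8 from S to R and install the angelate under neutral conditions that do not isomerise its Z double bond.

Step 16
Reactants: 28 C8 angelate enol triflate (4R,6R,7R,8R)
Product: 29 C6,C15-diol enol triflate (4R,6R,7S,8R)
Conditions: HF·pyridine, pyridine, THF, 0 °C to rt
Reagents that add atoms: none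
Why: Fluoride-mediated desilylation removes the triethylsilyl (C6) and tert-butyldimethylsilyl (C15) ethers, while the enol triflate, the angelate and the enoate are stable to buffered HF.

Step 17
Reactants: 29 C6,C15-diol enol triflate (4R,6R,7S,8R)
Product: 30 CNP0167542.1 (4R,6R,7S,8R; target)
Conditions: Pd(PPh3)4 (10 mol %), CO (1 atm), n-Bu3N, LiCl, MeCN, 65 °C
Reagents that add atoms: carbon monoxide, [C-]#[O+]
Why: Palladium-catalysed carbonylative lactonisation (oxidative addition to the enol triflate, CO insertion, acyl transfer to the C6 hydroxyl) closes the five-membered α-methylene lactone with C12 from CO, and the primary C15 hydroxyl should not compete because it would have to form an eight-membered ring.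

**Compound list**

1 | (S)-4-benzyloxazolidin-2-one | O=C1N[C@@H](Cc2ccccc2)CO1 | starting material
2 | hex-5-enoyl chloride | C=CCCCC(=O)Cl | starting material
3 | (S)-4-benzyl-3-(hex-5-enoyl)oxazolidin-2-one | C=CCCCC(=O)N1[C@@H](Cc2ccccc2)COC1=O | intermediate
4 | propargyl bromide (3-bromoprop-1-yne) | C#CCBr | starting material
5 | sodium (Z)-enolate of 3 | C=CCC/C=C(\[O-])N1[C@@H](Cc2ccccc2)COC1=O.[Na+] | intermediate
6 | (S)-4-benzyl-3-[(2R)-2-(prop-2-yn-1-yl)hex-5-enoyl]oxazolidin-2-one | C=CCC[C@H](CC#C)C(=O)N1[C@@H](Cc2ccccc2)COC1=O | intermediate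
7 | (2R)-2-(but-3-en-1-yl)pent-4-yn-1-ol | C=CCC[C@@H](CO)CC#C | intermediate
8 | tert-butyl{[(2R)-2-(but-3-en-1-yl)pent-4-yn-1-yl]oxy}dimethylsilane | C=CCC[C@@H](CO[Si](C)(C)C(C)(C)C)CC#C | intermediate
9 | 3-bromobut-3-en-1-ol | C=C(Br)CCO | starting material
10 | 3-bromobut-3-enal | C=C(Br)CC=O | intermediate
11 | (E)-alkenylzirconocene chloride from 8 (Zr on C7) | C=CCC[C@@H](CO[Si](C)(C)C(C)(C)C)C/C=C/[Zr](Cl)(C1C=CC=C1)C1C=CC=C1 | intermediate
12 | (E)-alkenyl(methyl)zinc from 11 (Zn on C7) | C=CCC[C@@H](CO[Si](C)(C)C(C)(C)C)C/C=C/[Zn]C | intermediate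
13 | (4S,5E,8R)-2-bromo-8-{[tert-butyl(dimethyl)silyl]oxymethyl}dodeca-1,5,11-trien-4-ol (germacrane locants 4R,8S) | C=CCC[C@@H](CO[Si](C)(C)C(C)(C)C)C/C=C/[C@@H](O)CC(Br)=C | intermediate
14 | tert-butyl bromoacetate | CC(C)(C)OC(=O)CBr | starting material
15 | sodium alkoxide of 13 | C=CCC[C@@H](CO[Si](C)(C)C(C)(C)C)C/C=C/[C@@H]([O-])CC(Br)=C.[Na+] | intermediate
16 | tert-butyl 2-{[(4S,5E,8R)-2-bromo-8-{[tert-butyl(dimethyl)silyl]oxymethyl}dodeca-1,5,11-trien-4-yl]oxy}acetate | C=CCC[C@@H](CO[Si](C)(C)C(C)(C)C)C/C=C/[C@@H](OCC(=O)OC(C)(C)C)CC(Br)=C | intermediate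
17 | 2-{[(4S,5E,8R)-2-bromo-8-{[tert-butyl(dimethyl)silyl]oxymethyl}dodeca-1,5,11-trien-4-yl]oxy}acetaldehyde | C=CCC[C@@H](CO[Si](C)(C)C(C)(C)C)C/C=C/[C@@H](OCC=O)CC(Br)=C | intermediate
18 | oxime of 17 (E/Z mixture at C=N) | C=CCC[C@@H](CO[Si](C)(C)C(C)(C)C)C/C=C/[C@@H](OCC=NO)CC(Br)=C | intermediate
19 | nitrile oxide from 18 (O8–CH2–C≡N–O) | C=CCC[C@@H](CO[Si](C)(C)C(C)(C)C)C/C=C/[C@@H](OCC#[N+][O-])CC(Br)=C | intermediate
20 | (3R,3aR,4S)-4-(2-bromoprop-2-en-1-yl)-3-[(2R)-2-{[tert-butyl(dimethyl)silyl]oxymethyl}hex-5-en-1-yl]-3a,4-dihydro-3H,6H-furo[3,4-c]isoxazole (germacrane locants 4R,6R,7R,8S) | C=CCC[C@@H](CO[Si](C)(C)C(C)(C)C)C[C@H]1ON=C2CO[C@@H](CC(Br)=C)[C@H]12 | intermediate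
21 | analogue of 20 in which the 2-bromoallyl group is the 2-(methoxycarbonyl)allyl group (4R,6R,7R,8S) | C=CCC[C@@H](CO[Si](C)(C)C(C)(C)C)C[C@H]1ON=C2CO[C@@H](CC(=C)C(=O)OC)[C@H]12 | intermediate
22 | tricycle: ten-membered ring C1–C10 with E C1=C10 enoate, fused at C6–C7 to the isoxazoline and at C7–C8 to the tetrahydrofuran; C15 OTBS (4R,6R,7R,8S) | COC(=O)/C1=C/CC[C@@H](CO[Si](C)(C)C(C)(C)C)C[C@H]2ON=C3CO[C@@H](C1)[C@H]23 | intermediate
23 | β-hydroxy ketone: C6–OH, C11 ketone in a tetrahydrofuran-3-one fused at C7–C8 to the ten-membered ring (4R,6R,7S,8S) | COC(=O)/C1=C/CC[C@@H](CO[Si](C)(C)C(C)(C)C)C[C@@H](O)[C@@H]2C(=O)CO[C@H]2C1 | intermediate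
24 | C6 triethylsilyl ether of 23 (4R,6R,7R,8S) | COC(=O)/C1=C/CC[C@@H](CO[Si](C)(C)C(C)(C)C)C[C@@H](O[Si](CC)(CC)CC)[C@@H]2C(=O)CO[C@H]2C1 | intermediate
25 | trivalent samarium enolate (C11(OSmI2)=C13H2) and C8 samarium alkoxide from 24 | COC(=O)/C1=C/CC[C@@H](CO[Si](C)(C)C(C)(C)C)C[C@@H](O[Si](CC)(CC)CC)[C@H](C(=C)O[Sm](I)I)[C@@H](O[Sm](I)I)C1 | intermediate
26 | monocyclic enoate with C7 1-(triflyloxy)vinyl group, C6 OTES, C15 OTBS and free C8–OH (4R,6R,7R,8S) | COC(=O)/C1=C/CC[C@@H](CO[Si](C)(C)C(C)(C)C)C[C@@H](O[Si](CC)(CC)CC)[C@H](C(=C)OS(=O)(=O)C(F)(F)F)[C@@H](O)C1 | intermediate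
27 | angelic acid ((Z)-2-methylbut-2-enoic acid) | C/C=C(/C)C(=O)O | starting material
28 | C8 angelate of 26 with inverted C8 (4R,6R,7R,8R) | COC(=O)/C1=C/CC[C@@H](CO[Si](C)(C)C(C)(C)C)C[C@@H](O[Si](CC)(CC)CC)[C@H](C(=C)OS(=O)(=O)C(F)(F)F)[C@H](OC(=O)/C(C)=C\C)C1 | intermediate
29 | desilylated 28: C6–OH, C15–OH, C7 1-(triflyloxy)vinyl, C8 angelate (4R,6R,7S,8R) | COC(=O)/C1=C/CC[C@@H](CO)C[C@@H](O)[C@H](C(=C)OS(=O)(=O)C(F)(F)F)[C@H](OC(=O)/C(C)=C\C)C1 | intermediate
30 | CNP0167542.1 (4R,6R,7S,8R; 1(10)E) | C=C1C(=O)O[C@@H]2C[C@H](CO)CC/C=C(/C(=O)OC)C[C@@H](OC(=O)/C(C)=C\C)[C@@H]12 | target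

**Count and risks**

Total step count: 17. Longest linear sequence: 16 steps (steps 1–4 and 6–17 from 1 and 2; step 5 makes aldehyde 10 in a side branch).

Steps most likely to fail:

Step 11. The ring closure may lose to intermolecular metathesis (oligomerisation), or turn over slowly, because one partner is an electron-poor 1,1-disubstituted alkene and the ring is ten-membered. The fallback sets out from 21 and returns at 22. The ester of 21 is reduced with i-Bu2AlH at −78 °C to the 2-substituted allylic alcohol F1. Ring-closing metathesis of this more electron-rich olefin (second-generation Grubbs catalyst, CH2Cl2, 40 °C, 1 mM) should give the ten-membered allylic alcohol F2. MnO2 then gives the enal F3, buffered NaClO2 with 2-methylbut-2-ene gives the acid F4, and trimethylsilyldiazomethane in MeOH gives 22.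

Step 14. The samarium enolate may be protonated before it is sulfonylated, the C8 alkoxide may be sulfonylated as well, or the enoate may be reduced. The fallback sets out from 24 and returns at 26. SmI2 in THF–MeOH at −78 °C gives, by protonation of the enolate, the hydroxy methyl ketone F5. The free C8 hydroxyl is capped with Me3SiCl and imidazole as the trimethylsilyl ether F6. Kinetic deprotonation of the methyl group with KN(SiMe3)2 at −78 °C and trapping with the same pyridyl triflimide give the enol triflate F7. Citric acid in MeOH then removes only the trimethylsilyl ether and gives 26.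

Step 15. Substitution at the hindered ring carbinol C8 may be outrun by elimination toward C7 or C9, or the alcohol may not react. The fallback sets out from 26 and returns at 28. Chloromethanesulfonyl chloride and pyridine give the chloromethanesulfonate F8. Cesium angelate (from angelic acid and Cs2CO3) with 18-crown-6 in toluene should displace it with inversion to give 28.

**Further compounds**

F1 | step 11 | allylic alcohol from ester reduction of 21 | C=CCC[C@@H](CO[Si](C)(C)C(C)(C)C)C[C@H]1ON=C2CO[C@@H](CC(=C)CO)[C@H]12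
F2 | step 11 | ten-membered ring allylic alcohol (C14 as CH2OH) | OC/C1=C/CC[C@@H](CO[Si](C)(C)C(C)(C)C)C[C@H]2ON=C3CO[C@@H](C1)[C@H]23
F3 | step 11 | ten-membered ring enal (C14 as CHO) | O=C/C1=C/CC[C@@H](CO[Si](C)(C)C(C)(C)C)C[C@H]2ON=C3CO[C@@H](C1)[C@H]23
F4 | step 11 | ten-membered ring carboxylic acid (C14 as CO2H) | OC(=O)/C1=C/CC[C@@H](CO[Si](C)(C)C(C)(C)C)C[C@H]2ON=C3CO[C@@H](C1)[C@H]23
F5 | step 14 | C7 acetyl compound with free C8–OH and C6 OTES | COC(=O)/C1=C/CC[C@@H](CO[Si](C)(C)C(C)(C)C)C[C@@H](O[Si](CC)(CC)CC)[C@H](C(C)=O)[C@@H](O)C1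
F6 | step 14 | C8 trimethylsilyl ether of F5 | COC(=O)/C1=C/CC[C@@H](CO[Si](C)(C)C(C)(C)C)C[C@@H](O[Si](CC)(CC)CC)[C@H](C(C)=O)[C@@H](O[Si](C)(C)C)C1
F7 | step 14 | C11 enol triflate of F6 | COC(=O)/C1=C/CC[C@@H](CO[Si](C)(C)C(C)(C)C)C[C@@H](O[Si](CC)(CC)CC)[C@H](C(=C)OS(=O)(=O)C(F)(F)F)[C@@H](O[Si](C)(C)C)C1
F8 | step 15 | C8 chloromethanesulfonate of 26 | COC(=O)/C1=C/CC[C@@H](CO[Si](C)(C)C(C)(C)C)C[C@@H](O[Si](CC)(CC)CC)[C@H](C(=C)OS(=O)(=O)C(F)(F)F)[C@@H](OS(=O)(=O)CCl)C1
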